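**Assumptions (one line each).** Commercial starting materials are 6‑methoxy‑1‑tetralone, ethyl vinyl ketone and 4‑methoxy‑2‑methylphenol. The sense of induction of (S)‑1‑phenylethylamine in step 3 is assigned by analogy with the 2‑methylcyclohexanone/MVK case; if it proves opposite, use the (R)‑amine.

## Retrosynthetic overview

1. The quinone comes from CAN oxidation of a 2,5‑dimethoxy‑3‑methylbenzyl group; the isopropylidene comes from a mixed McMurry coupling of a ring ketone with acetone.
2. The ring ketone plus the propanoic acid chain (a δ‑keto acid) come from a cyclohexenone by oxidative excision of one carbon. That cyclohexenone comes from Birch dearomatisation of an anisole ring carried through the synthesis as a masked keto acid; the same step sets the CH stereocentre bearing the acid chain.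
3. The secondary methyl comes from ketone methylenation and hydrogenation. The benzylic quaternary centre and the trans ring fusion come from Li/NH3 reductive benzylation of a tricyclic enone.
4. The tricyclic enone comes from a chiral‑imine Robinson annulation of 6‑methoxy‑1‑methyl‑2‑tetralone with ethyl vinyl ketone; the tetralone comes from 6‑methoxy‑1‑tetralone.
5. Ring order: the tetralone carbocycle (future isopropylidene ring) is present from the start, the trimethylcyclohexane ring is annulated second, the anisole ring is destroyed late, and the quinone is unveiled last.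

## Route

**Step 1**
Reactants: 1, 6‑methoxy‑1‑tetralone
Product: 2, 7‑methoxy‑4‑methyl‑1,2‑dihydronaphthalene
Conditions: MeMgBr, THF, 0 °C to rt; then TsOH (cat.), toluene, reflux
Reagents that add atoms: methylmagnesium bromide, C[Mg]Br
Why: Grignard addition, then E1 dehydration of the benzylic tertiary alcohol to the conjugated alkene; no stereocentre.

**Step 2**
Reactants: 2
Product: 3, 6‑methoxy‑1‑methyl‑3,4‑dihydronaphthalen‑2(1H)‑one (racemic)
Conditions: mCPBA, CH2Cl2/aq. NaHCO3, 0 °C; then TsOH (cat.), toluene, rt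
Reagents that add atoms: mCPBA, OOC(=O)c1cccc(Cl)c1
Why: Epoxidation, then Meinwald rearrangement through the benzylic tertiary cation with a 1,2‑hydride shift gives the 2‑tetralone; the C1 stereocentre is racemic and is erased in step 3.

**Step 3**
Reactants: 3; 4, ethyl vinyl ketone (pent‑1‑en‑3‑one)
Product: 5, (S)‑6‑methoxy‑1‑methyl‑1‑(3‑oxopentyl)‑3,4‑dihydronaphthalen‑2(1H)‑one
Conditions: (S)‑1‑phenylethylamine, TsOH (cat.), toluene, Dean–Stark; then 4, THF, rt; then 20% aq. AcOH
Reagents that add atoms: none (4 is incorporated as a reactant)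
Why: d'Angelo deracemising Michael addition; the aryl‑conjugated secondary enamine tautomer of the chiral imine adds to the enone on the face anti to the auxiliary phenyl, which sets the first quaternary stereocentre.

**Step 4**
Reactants: 5
Product: 6, (4aR)‑7‑methoxy‑1,4a‑dimethyl‑4,4a,9,10‑tetrahydrophenanthren‑2(3H)‑one
Conditions: NaOMe, MeOH, 60 °C
Reagents that add atoms: none
Why: Intramolecular aldol condensation completes the Robinson annulation; the quaternary centre is not epimerisable.

**Step 5**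
Reactants: 7, 4‑methoxy‑2‑methylphenol
Product: 8, 2‑hydroxy‑5‑methoxy‑3‑methylbenzaldehyde
Conditions: MgCl2, Et3N, (CH2O)n, MeCN, reflux
Reagents that add atoms: paraformaldehyde, C=O
Why: Magnesium‑phenoxide‑directed ortho‑formylation (Casnati–Skattebøl); only one ortho position is free.

**Step 6**
Reactants: 8
Product: 9, 2‑(benzyloxy)‑5‑methoxy‑3‑methylbenzaldehyde
Conditions: BnBr, K2CO3, DMF, rt
Reagents that add atoms: benzyl bromide, BrCc1ccccc1
Why: Williamson etherification masks the phenol for the enolate alkylation.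

**Step 7**
Reactants: 9
Product: 10, [2‑(benzyloxy)‑5‑methoxy‑3‑methylphenyl]methanol
Conditions: NaBH4, MeOH, 0 °C
Reagents that add atoms: none
Why: Hydride reduction of the aldehyde.

**Step 8**
Reactants: 10
Product: 11, 2‑(benzyloxy)‑1‑(bromomethyl)‑5‑methoxy‑3‑methylbenzene
Conditions: PBr3, CH2Cl2, 0 °C
Reagents that add atoms: phosphorus tribromide, BrP(Br)Br
Why: Conversion of the benzylic alcohol to the bromide.

**Step 9**
Reactants: 6; 11
Product: 12, (1R,4aR,10aS)‑1‑{[2‑(benzyloxy)‑5‑methoxy‑3‑methylphenyl]methyl}‑7‑methoxy‑1,4a‑dimethyl‑3,4,4a,9,10,10a‑hexahydrophenanthren‑2(1H)‑one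
Conditions: Li (2.2 equiv), NH3(l)/THF, t‑BuOH (1 equiv), −78 °C; isoprene; then 11 in THF, −78 to −33 °C
Reagents that add atoms: none (11 is incorporated as a reactant)
Why: Stork reductive alkylation; protonation at the ring‑fusion carbon gives the trans‑fused enolate, which is benzylated at the methyl‑bearing carbon anti to the 1,3‑diaxial angular methyl (benzyl equatorial, methyl axial). The anisole ring survives because no excess metal or proton donor remains.

**Step 10**
Reactants: 12
Product: 13, (1R,4aR,10aR)‑1‑{[2‑(benzyloxy)‑5‑methoxy‑3‑methylphenyl]methyl}‑7‑methoxy‑1,4a‑dimethyl‑2‑methylidene‑1,2,3,4,4a,9,10,10a‑octahydrophenanthrene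
Conditions: Ph3PCH3Br, KOt‑Bu, toluene, 90 °C
Reagents that add atoms: methylenetriphenylphosphorane, C=P(c1ccccc1)(c1ccccc1)c1ccccc1
Why: Wittig methylenation of the hindered ketone; no stereocentre changes.

**Step 11**
Reactants: 13
Product: 14, 2‑{[(1S,2R,4aR,10aR)‑7‑methoxy‑1,2,4a‑trimethyl‑1,2,3,4,4a,9,10,10a‑octahydrophenanthren‑1‑yl]methyl}‑4‑methoxy‑6‑methylphenol
Conditions: H2 (3 atm), 10% Pd/C, EtOAc/EtOH, rt
Reagents that add atoms: none
Why: Heterogeneous hydrogenation delivers hydrogen to the face opposite the adjacent axial methyl, giving the equatorial secondary methyl cis to the quaternary methyl; the benzyl ether is hydrogenolysed in the same operation.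

**Step 12 (key step)**
Reactants: 14
Product: 15, (4aR,4bS,7R,8S,8aR)‑8‑[(2‑hydroxy‑5‑methoxy‑3‑methylphenyl)methyl]‑4b,7,8‑trimethyl‑4,4a,4b,5,6,7,8,8a,9,10‑decahydrophenanthren‑2(3H)‑one
Conditions: Li (excess), NH3(l)/THF/t‑BuOH, −33 °C; NH4Cl; then 3 M HCl, MeOH/THF, 50 °C
Reagents that add atoms: water, O
Why: Birch reduction; the free phenol is present as its phenoxide and is not reduced, so only the anisole ring goes to the 2,5‑dihydroanisole. Enol‑ether hydrolysis and conjugation then give the cyclohexenone, with the γ‑carbon protonated anti to the adjacent angular methyl (the known podocarp‑8(14)‑en‑13‑one outcome), which sets the CH stereocentre.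

**Step 13**
Reactants: 15
Product: 16, (4aR,4bS,7R,8S,8aR)‑8‑[(2,5‑dimethoxy‑3‑methylphenyl)methyl]‑4b,7,8‑trimethyl‑4,4a,4b,5,6,7,8,8a,9,10‑decahydrophenanthren‑2(3H)‑one
Conditions: MeI, Cs2CO3, DMF, rt
Reagents that add atoms: iodomethane, CI
Why: O‑methylation of the hindered phenol; this protects the arene for the oxidative cleavage and gives the hydroquinone dimethyl ether needed for the final oxidation.

**Step 14**
Reactants: 16
Product: 17, 3‑[(1S,4aR,5S,6R,8aR)‑5‑[(2,5‑dimethoxy‑3‑methylphenyl)methyl]‑5,6,8a‑trimethyl‑2‑oxodecahydronaphthalen‑1‑yl]propanoic acid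
Conditions: KMnO4 (cat.), NaIO4, K2CO3, t‑BuOH/H2O, rt
Reagents that add atoms: sodium periodate, [Na+].[O-]I(=O)(=O)=O; potassium permanganate, [K+].[O-][Mn](=O)(=O)=O; water, O
Why: Lemieux–von Rudloff cleavage of the enone C=C; the ring carbon becomes the ketone, the =CH carbon is lost as formate/CO2 and the former carbonyl carbon becomes CO2H. Aryl methyl ethers are inert, and the mild conditions keep the α‑stereocentre, which is also the equatorial, thermodynamic epimer.

**Step 15**
Reactants: 17
Product: 18, 3‑[(1S,4aR,5S,6R,8aR)‑5‑[(2,5‑dimethoxy‑3‑methylphenyl)methyl]‑5,6,8a‑trimethyl‑2‑(propan‑2‑ylidene)decahydronaphthalen‑1‑yl]propanoic acid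
Conditions: TiCl4, Zn, pyridine, THF, reflux; slow addition of 17 with acetone (10 equiv)
Reagents that add atoms: acetone, CC(C)=O
Why: Mixed McMurry coupling (ketyl coupling on low‑valent Ti, then deoxygenation) with excess acetone gives the tetrasubstituted isopropylidene directly. The conditions are non‑basic, so the adjacent CH centre is not deliberately enolised, and the carboxylic acid is tolerated with excess reagent.

**Step 16**
Reactants: 18
Product: 19, 3‑[(1S,4aR,5S,6R,8aR)‑5,6,8a‑trimethyl‑5‑[(5‑methyl‑3,6‑dioxocyclohexa‑1,4‑dien‑1‑yl)methyl]‑2‑(propan‑2‑ylidene)decahydronaphthalen‑1‑yl]propanoic acid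
Conditions: CAN (2.5 equiv), MeCN/H2O, 0 °C
Reagents that add atoms: water, O
Why: CAN oxidative demethylation of the hydroquinone dimethyl ether to the p‑quinone; the acid and the tetrasubstituted alkene are tolerated at 0 °C and no stereocentre is touched.

## Compound list

1 | 6‑methoxy‑1‑tetralone | COc1ccc2c(c1)CCCC2=O | starting material
2 | 7‑methoxy‑4‑methyl‑1,2‑dihydronaphthalene | COc1ccc2c(c1)CCC=C2C | intermediate
3 | 6‑methoxy‑1‑methyl‑3,4‑dihydronaphthalen‑2(1H)‑one (racemic) | COc1ccc2c(c1)CCC(=O)C2C | intermediate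
4 | ethyl vinyl ketone | C=CC(=O)CC | starting material
5 | (S)‑6‑methoxy‑1‑methyl‑1‑(3‑oxopentyl)‑3,4‑dihydronaphthalen‑2(1H)‑one | O=C1CCc2cc(OC)ccc2[C@]1(C)CCC(=O)CC | intermediate
6 | (4aR)‑7‑methoxy‑1,4a‑dimethyl‑4,4a,9,10‑tetrahydrophenanthren‑2(3H)‑one | CC1=C2CCc3cc(OC)ccc3[C@]2(C)CCC1=O | intermediate
7 | 4‑methoxy‑2‑methylphenol | Cc1cc(OC)ccc1O | starting material
8 | 2‑hydroxy‑5‑methoxy‑3‑methylbenzaldehyde | Cc1cc(OC)cc(C=O)c1O | intermediate
9 | 2‑(benzyloxy)‑5‑methoxy‑3‑methylbenzaldehyde | Cc1cc(OC)cc(C=O)c1OCc1ccccc1 | intermediate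
10 | [2‑(benzyloxy)‑5‑methoxy‑3‑methylphenyl]methanol | Cc1cc(OC)cc(CO)c1OCc1ccccc1 | intermediate
11 | 2‑(benzyloxy)‑1‑(bromomethyl)‑5‑methoxy‑3‑methylbenzene | Cc1cc(OC)cc(CBr)c1OCc1ccccc1 | intermediate
12 | (1R,4aR,10aS)‑1‑benzylated trans‑fused tricyclic ketone (see step 9) | Cc1cc(OC)cc(C[C@]2(C)[C@H]3CCc4cc(OC)ccc4[C@]3(C)CCC2=O)c1OCc1ccccc1 | intermediate
13 | (1R,4aR,10aR)‑2‑methylidene analogue of 12 (see step 10) | Cc1cc(OC)cc(C[C@]2(C)[C@H]3CCc4cc(OC)ccc4[C@]3(C)CCC2=C)c1OCc1ccccc1 | intermediate
14 | 2‑{[(1S,2R,4aR,10aR)‑7‑methoxy‑1,2,4a‑trimethyl‑octahydrophenanthren‑1‑yl]methyl}‑4‑methoxy‑6‑methylphenol | Cc1cc(OC)cc(C[C@]2(C)[C@H]3CCc4cc(OC)ccc4[C@]3(C)CC[C@H]2C)c1O | intermediate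
15 | (4aR,4bS,7R,8S,8aR)‑tricyclic enone phenol (see step 12) | Cc1cc(OC)cc(C[C@]2(C)[C@H]3CCC4=CC(=O)CC[C@H]4[C@]3(C)CC[C@H]2C)c1O | intermediate
16 | (4aR,4bS,7R,8S,8aR)‑tricyclic enone, dimethoxyarene (see step 13) | Cc1cc(OC)cc(C[C@]2(C)[C@H]3CCC4=CC(=O)CC[C@H]4[C@]3(C)CC[C@H]2C)c1OC | intermediate
17 | 3‑[(1S,4aR,5S,6R,8aR)‑5‑[(2,5‑dimethoxy‑3‑methylphenyl)methyl]‑5,6,8a‑trimethyl‑2‑oxodecahydronaphthalen‑1‑yl]propanoic acid | Cc1cc(OC)cc(C[C@]2(C)[C@H]3CCC(=O)[C@@H](CCC(=O)O)[C@]3(C)CC[C@H]2C)c1OC | intermediate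
18 | 3‑[(1S,4aR,5S,6R,8aR)‑5‑[(2,5‑dimethoxy‑3‑methylphenyl)methyl]‑5,6,8a‑trimethyl‑2‑(propan‑2‑ylidene)decahydronaphthalen‑1‑yl]propanoic acid | Cc1cc(OC)cc(C[C@]2(C)[C@H]3CCC(=C(C)C)[C@@H](CCC(=O)O)[C@]3(C)CC[C@H]2C)c1OC | intermediate
19 | 3‑[(1S,4aR,5S,6R,8aR)‑5,6,8a‑trimethyl‑5‑[(5‑methyl‑3,6‑dioxocyclohexa‑1,4‑dien‑1‑yl)methyl]‑2‑(propan‑2‑ylidene)decahydronaphthalen‑1‑yl]propanoic acid | CC1=CC(=O)C=C(C[C@]2(C)[C@H]3CCC(=C(C)C)[C@@H](CCC(=O)O)[C@]3(C)CC[C@H]2C)C1=O | target

## Step count

Total steps: 16. Longest linear sequence: 12 (steps 1–4 and 9–16); steps 5–8 form a four‑step side branch to bromide 11.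

## Steps most likely to fail, with fallbacks

1. **Step 12 (Birch dearomatisation and conjugation).** The hindered anisole may reduce incompletely, and the new CH centre may form as an epimer mixture. Fallback: drop the arene‑as‑keto‑acid tactic and build the bicyclic core from the Wieland–Miescher‑type diketone (2‑methylcyclohexane‑1,3‑dione + ethyl vinyl ketone). The propanoate is then installed on the ring ketone by enol triflate formation and Negishi coupling with the zinc homoenolate, followed by hydroboration–oxidation of the resulting alkene.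

2. **Step 15 (McMurry isopropylidenation).** The hindered α‑branched keto acid may homocouple, epimerise at the α‑carbon, or interfere through the free acid. Fallback: esterify 17, add isopropenylmagnesium bromide/CeCl3 to the ketone, then carry out Et3SiH/BF3·OEt2 ionic reduction of the tertiary allylic alcohol with allylic transposition to the tetrasubstituted alkene, and saponify before step 16.

3. **Step 9 (reductive benzylation).** The fully substituted enolate and the ortho‑substituted benzyl bromide may give O‑alkylation or simple protonation. Fallback: Stork deconjugative C‑benzylation of the potassium dienolate of 6 (t‑BuOK, then 11), followed by hydrogenation of the resulting β,γ‑alkene to set the trans ring fusion.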